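**Retrosynthetic overview**
1. Target ⇐ tetramethyl ether (global O-demethylation) ⇐ C6–aryl bond: 1,4-addition of the 3,4-dimethoxyphenyl group to the C6=C7 enone of a cross-conjugated trienone, anti to the aryl group already on C5.
2. Trienone ⇐ (5R)-5-(3,5-dimethoxyphenyl)cyclohept-2-en-1-one: styryl conjugate addition/Saegusa–Ito oxidation at C3, then α′-silylation/Saegusa–Ito oxidation across C6–C7.
3. Key disconnection, C5–aryl: (3,5-dimethoxyphenyl)boronic acid + cyclohept-4-en-1-one, joined by an enantioselective oxidative redox-relay Heck arylation that also moves the ring double bond into conjugation (C2=C3).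
4. Enabling feature: in the seven-membered ring the aryl-bearing C5 is homoallylic to the enone (C5–C4–C3=C2–C1=O). A C4=C5 alkene, whose carbons are related by the mirror plane through C1 and the C4=C5 midpoint of the C7 ketone, therefore lets palladium walk from C4 via C3 to C2.
5. Ring order: no ring is closed in the route; the seven-membered carbocycle enters as the alkenone and the three benzene rings arrive intact.

Key step: step 1

Remark: cyclohept-4-en-1-one is taken as a purchased compound, and the ligand enantiomer in step 1 is assumed to be the one that delivers the 5R enone (its antipode is used otherwise).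

**Step 1**
Reactants: 1 cyclohept-4-en-1-one; 2 (3,5-dimethoxyphenyl)boronic acid
Product: 3 (5R)-5-(3,5-dimethoxyphenyl)cyclohept-2-en-1-one
Conditions: 2 (2 equiv), Pd(MeCN)2(OTs)2 (6 mol %), Cu(OTf)2 (6 mol %), (S)-4-tert-butyl-2-[5-(trifluoromethyl)pyridin-2-yl]-4,5-dihydrooxazole (13 mol %), 3 Å molecular sieves, O2 (1 atm), DMF, 25 °C
Reagents that add atoms: none
Why: Proposed new method: an enantioselective oxidative redox-relay Heck arylation of a symmetrical cycloalkenone, in which the aryl–palladium species formed by transmetalation from 2 adds syn across C4=C5 of 1 (aryl to C5, metal to C4), the metal walks from C4 to C3 by β-hydride elimination and reinsertion on the same ring face, a last β-hydride elimination of a C2 hydrogen gives the C2=C3 enone, and O2 with Cu(OTf)2 returns zerovalent palladium to divalent palladium. The closest known reaction types are the pyridine-oxazoline–palladium redox-relay Heck arylation of acyclic γ,δ-alkenyl ketones with arylboronic acids, which ends in the α,β-unsaturated ketone, and the asymmetric Heck desymmetrisation of symmetrical cyclic cis-alkenes; their combination on a cycloalkenone is the new element. No ring is closed. The C5 stereocentre is set in the migratory insertion by the chiral ligand: the two alkene faces of 1 are homotopic (twofold axis through C1 and the C4=C5 midpoint), so the ligand only has to decide which of the two alkene carbons receives the aryl group. The step needs that site discrimination and a one-way relay, and the substrate secures the second: the syn aryl group leaves no syn β-hydrogen on C5, so palladium can only move towards C3, and the ketone two methylene groups away stops the walk at the conjugated C2=C3 position, which also tells the two sides of the ring apart for steps 2 to 6.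

**Step 2**
Reactants: 3 (5R)-5-(3,5-dimethoxyphenyl)cyclohept-2-en-1-one; 4 (E)-(2-bromoethenyl)benzene
Product: 6 trimethyl({(5R)-5-(3,5-dimethoxyphenyl)-3-[(E)-2-phenylethenyl]cyclohept-1-en-1-yl}oxy)silane (C3 epimers), via (E)-styrylmagnesium bromide 5 (not isolated)
Conditions: 4, Mg, THF, 25 °C; then CuBr·SMe2 (10 mol %), Me3SiCl, HMPA, 3, THF, −78 °C; Et3N, pentane work-up
Reagents that add atoms: chlorotrimethylsilane, C[Si](C)(C)Cl
Why: Copper-catalysed conjugate addition of the alkenyl Grignard reagent with in situ silylation should place the styryl group on C3 and fix the enolate regiospecifically as the C1=C2 silyl enol ether; the E geometry is carried over from 4, and the new C3 centre (either epimer) is removed in step 3.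

**Step 3**
Reactants: 6 trimethyl({(5R)-5-(3,5-dimethoxyphenyl)-3-[(E)-2-phenylethenyl]cyclohept-1-en-1-yl}oxy)silane
Product: 7 (5R)-5-(3,5-dimethoxyphenyl)-3-[(E)-2-phenylethenyl]cyclohept-2-en-1-one
Conditions: Pd(OAc)2 (10 mol %), O2 (1 atm), DMSO, 25 °C
Reagents that add atoms: none
Why: Saegusa–Ito oxidation, in which the palladium enolate formed from the silyl enol ether loses the C3 hydrogen by β-hydride elimination, should restore the C2=C3 double bond in conjugation with the ketone and the styryl group without touching C5.

**Step 4**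
Reactants: 7 (5R)-5-(3,5-dimethoxyphenyl)-3-[(E)-2-phenylethenyl]cyclohept-2-en-1-one
Product: 8 trimethyl({(4R)-4-(3,5-dimethoxyphenyl)-6-[(E)-2-phenylethenyl]cyclohepta-1,6-dien-1-yl}oxy)silane
Conditions: LiN(i-Pr)2 (commercial solution), Me3SiCl (in situ quench), THF, −78 °C; Et3N, pentane work-up
Reagents that add atoms: chlorotrimethylsilane, C[Si](C)(C)Cl
Why: Kinetic deprotonation of the enone at the α′ carbon (C7 of 7) with internal silyl quench should give the cross-conjugated silyl dienol ether rather than the γ (C4) trienol ether, which marks the C6–C7 bond for desaturation and leaves the stereocentre alone.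

**Step 5**
Reactants: 8 trimethyl({(4R)-4-(3,5-dimethoxyphenyl)-6-[(E)-2-phenylethenyl]cyclohepta-1,6-dien-1-yl}oxy)silane
Product: 9 (5S)-5-(3,5-dimethoxyphenyl)-3-[(E)-2-phenylethenyl]cyclohepta-2,6-dien-1-one
Conditions: Pd(OAc)2 (10 mol %), O2 (1 atm), DMSO, 25 °C
Reagents that add atoms: none
Why: A second Saegusa–Ito oxidation, by β-hydride elimination of a C6 hydrogen from the C7-bound palladium enolate, should give the cross-conjugated trienone whose only unsubstituted enone β-carbon is C6, next to the C5 stereocentre (same spatial arrangement; the descriptor changes to S by priority only).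

**Step 6**
Reactants: 9 (5S)-5-(3,5-dimethoxyphenyl)-3-[(E)-2-phenylethenyl]cyclohepta-2,6-dien-1-one; 10 (3,4-dimethoxyphenyl)boronic acid
Product: 11 (5S,6S)-6-(3,4-dimethoxyphenyl)-5-(3,5-dimethoxyphenyl)-3-[(E)-2-phenylethenyl]cyclohept-2-en-1-one
Conditions: 10 (2 equiv), [Rh(OH)(cod)]2 (3 mol %), dioxane/H2O 10:1, 25 °C
Reagents that add atoms: none
Why: Rhodium-catalysed 1,4-addition of the arylboronic acid (Hayashi–Miyaura reaction) should occur at the disubstituted C6=C7 enone rather than at the fully substituted C3, with the aryl–rhodium species inserting on the face of C6 opposite to the neighbouring C5 aryl group (as for 4-substituted cycloalkenones), which sets C6 trans to C5; the base-free hydroxo catalyst at 25 °C is chosen to avoid γ-deprotonation at C5.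

**Step 7**
Reactants: 11 (5S,6S)-6-(3,4-dimethoxyphenyl)-5-(3,5-dimethoxyphenyl)-3-[(E)-2-phenylethenyl]cyclohept-2-en-1-one
Product: 12 (5S,6S)-6-(3,4-dihydroxyphenyl)-5-(3,5-dihydroxyphenyl)-3-[(E)-2-phenylethenyl]cyclohept-2-en-1-one
Conditions: BBr3 (8 equiv), CH2Cl2, −78 to 0 °C; then H2O
Reagents that add atoms: none
Why: Lewis-acid cleavage of the four aryl methyl ethers (boron coordination, then SN2 loss of the methyl group to bromide) should free the phenols on aqueous work-up; neither stereocentre is α to the carbonyl, and the low temperature is meant to keep the electron-rich rings from attacking the activated dienone.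

**Compound list**
1 | cyclohept-4-en-1-one | O=C1CCC=CCC1 | starting material
2 | (3,5-dimethoxyphenyl)boronic acid | COc1cc(OC)cc(B(O)O)c1 | starting material
3 | (5R)-5-(3,5-dimethoxyphenyl)cyclohept-2-en-1-one | O=C1C=CC[C@H](c2cc(OC)cc(OC)c2)CC1 | intermediate
4 | (E)-(2-bromoethenyl)benzene | Br/C=C/c1ccccc1 | starting material
5 | (E)-(2-phenylethenyl)magnesium bromide (not isolated) | Br[Mg]/C=C/c1ccccc1 | intermediate
6 | trimethyl({(5R)-5-(3,5-dimethoxyphenyl)-3-[(E)-2-phenylethenyl]cyclohept-1-en-1-yl}oxy)silane, C3 epimers | C[Si](C)(C)OC1=CC(/C=C/c2ccccc2)C[C@H](c2cc(OC)cc(OC)c2)CC1 | intermediate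
7 | (5R)-5-(3,5-dimethoxyphenyl)-3-[(E)-2-phenylethenyl]cyclohept-2-en-1-one | O=C1C=C(/C=C/c2ccccc2)C[C@H](c2cc(OC)cc(OC)c2)CC1 | intermediate
8 | trimethyl({(4R)-4-(3,5-dimethoxyphenyl)-6-[(E)-2-phenylethenyl]cyclohepta-1,6-dien-1-yl}oxy)silane | C[Si](C)(C)OC1=CC[C@@H](c2cc(OC)cc(OC)c2)CC(/C=C/c2ccccc2)=C1 | intermediate
9 | (5S)-5-(3,5-dimethoxyphenyl)-3-[(E)-2-phenylethenyl]cyclohepta-2,6-dien-1-one | O=C1C=C(/C=C/c2ccccc2)C[C@H](c2cc(OC)cc(OC)c2)C=C1 | intermediate
10 | (3,4-dimethoxyphenyl)boronic acid | COc1ccc(B(O)O)cc1OC | starting material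
11 | (5S,6S)-6-(3,4-dimethoxyphenyl)-5-(3,5-dimethoxyphenyl)-3-[(E)-2-phenylethenyl]cyclohept-2-en-1-one | O=C1C=C(/C=C/c2ccccc2)C[C@H](c2cc(OC)cc(OC)c2)[C@@H](c2ccc(OC)c(OC)c2)C1 | intermediate
12 | (5S,6S)-6-(3,4-dihydroxyphenyl)-5-(3,5-dihydroxyphenyl)-3-[(E)-2-phenylethenyl]cyclohept-2-en-1-one | O=C1C=C(/C=C/c2ccccc2)C[C@H](c2cc(O)cc(O)c2)[C@@H](c2ccc(O)c(O)c2)C1 | target

Total step count: 7. Longest linear sequence: 7 steps (1 to 12).

**Steps most likely to fail**

Step 1 (proposed new method). The ligand may discriminate poorly between the two alkene carbons, and palladium hydride may leave the ring before the double bond has reached conjugation, which would give low enantiomeric purity and alkene isomers. The fallback uses only known reaction types, sets out from boronic acid 2 (with purchased dione) and rejoins the route at 7. Cycloheptane-1,3-dione F1 is converted (EtOH, TsOH, toluene, reflux) into the vinylogous ester 3-ethoxycyclohept-2-en-1-one F2. α′-Dehydrogenation (LiN(i-Pr)2, THF, −78 °C, then N-tert-butylbenzenesulfinimidoyl chloride) should give 3-ethoxycyclohepta-2,6-dien-1-one F3. Hayashi–Miyaura addition of 2 ([RhCl(C2H4)2]2, BINAP enantiomer chosen for 6R, KOH, dioxane/H2O) to its only unsubstituted enone β-carbon should give (6R)-6-(3,5-dimethoxyphenyl)-3-ethoxycyclohept-2-en-1-one F4. A Stork–Danheiser sequence then follows: 1,2-addition of Grignard reagent 5 (CeCl3, THF, −78 °C) gives the carbinol (6R)-6-(3,5-dimethoxyphenyl)-3-ethoxy-1-[(E)-2-phenylethenyl]cyclohept-2-en-1-ol F5, and aqueous HCl should convert it into 7. In this variant the C5–aryl bond is made by a conventional 1,4-addition and the styryl-bearing carbon is the former carbonyl carbon.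

Step 6. Deprotonation of 9 at C5 (γ to the new enone and benzylic) in the aqueous medium would erode the stereocentre before the aryl group arrives, and insertion at the hindered C6 may be slow enough for attack at the styryl terminus to compete. The fallback sets out from 9 and returns at 11, delivering the aryl group as a copper-bound nucleophile under aprotic, silylating conditions at low temperature. (3,4-Dimethoxyphenyl)magnesium bromide F6 (commercial solution) with CuBr·SMe2 and Me3SiCl in THF at −78 °C should give the silyl dienol ether trimethyl({(3R,4S)-3-(3,4-dimethoxyphenyl)-4-(3,5-dimethoxyphenyl)-6-[(E)-2-phenylethenyl]cyclohepta-1,6-dien-1-yl}oxy)silane F7. Brief hydrolysis (dilute aqueous HCl, THF, 0 °C) then returns 11.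

Step 4. Deprotonation of 7 at the γ carbon C4, towards the linear styryl-conjugated trienolate, may compete with the wanted α′ deprotonation; silylation of that enolate followed by step 5 would desaturate C4–C5 and erase the stereocentre. The fallback sets out from 3 and returns at 9, and makes the regiochemistry of enolisation irrelevant. Hayashi–Miyaura addition of (E)-(2-phenylethenyl)boronic acid F8 to 3 ([Rh(OH)(cod)]2, dioxane/H2O, 25 °C) should give the saturated ketone (5R)-5-(3,5-dimethoxyphenyl)-3-[(E)-2-phenylethenyl]cycloheptan-1-one F9 (C3 epimers). Twofold dehydrogenation with 2-iodoxybenzoic acid (DMSO, 70 °C) should converge on 9 whichever side is desaturated first; the oxidant is limited to two dehydrogenations so that the ring is not taken on to the tropone.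

**Further compounds**
F1 | step 1 | cycloheptane-1,3-dione | O=C1CC(=O)CCCC1
F2 | step 1 | 3-ethoxycyclohept-2-en-1-one | CCOC1=CC(=O)CCCC1
F3 | step 1 | 3-ethoxycyclohepta-2,6-dien-1-one | CCOC1=CC(=O)C=CCC1
F4 | step 1 | (6R)-6-(3,5-dimethoxyphenyl)-3-ethoxycyclohept-2-en-1-one | CCOC1=CC(=O)C[C@H](c2cc(OC)cc(OC)c2)CC1
F5 | step 1 | (6R)-6-(3,5-dimethoxyphenyl)-3-ethoxy-1-[(E)-2-phenylethenyl]cyclohept-2-en-1-ol, C1 epimers | CCOC1=CC(O)(/C=C/c2ccccc2)C[C@H](c2cc(OC)cc(OC)c2)CC1
F6 | step 6 | (3,4-dimethoxyphenyl)magnesium bromide | COc1ccc([Mg]Br)cc1OC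
F7 | step 6 | trimethyl({(3R,4S)-3-(3,4-dimethoxyphenyl)-4-(3,5-dimethoxyphenyl)-6-[(E)-2-phenylethenyl]cyclohepta-1,6-dien-1-yl}oxy)silane | C[Si](C)(C)OC1=C[C@H](c2ccc(OC)c(OC)c2)[C@@H](c2cc(OC)cc(OC)c2)CC(/C=C/c2ccccc2)=C1
F8 | step 4 | (E)-(2-phenylethenyl)boronic acid | OB(O)/C=C/c1ccccc1
F9 | step 4 | (5R)-5-(3,5-dimethoxyphenyl)-3-[(E)-2-phenylethenyl]cycloheptan-1-one, C3 epimers | O=C1CC(/C=C/c2ccccc2)C[C@H](c2cc(OC)cc(OC)c2)CC1
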